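The route opens the C5–C10 bond shared by rings A and B of a glucose-derived trans-decalin, so the ten-membered carbocycle is revealed with no macrocyclisation. The key step exploits the 1,3-relationship of C5 and C1 across C10: an axial C5 tertiary alkoxide and an equatorial C1 mesylate, antiperiplanar about C5–C10, collapse in one operation to the C5 ketone and the E-configured C1=C10 olefin. Its precursor is a 10β-methyl trans-decalin bearing the 1β-mesylate, a cis-4α,5α-diol with the 4β-methyl group, and 6α-PMB, 7β-TES and 8α-TBS ethers derived from O4, O3 and O2 of methyl α-D-glucopyranoside. Closure of the 4,5-epoxide, butenolide annulation, two acylations and C1=C10 epoxidation then finish the target.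

Key step: step 17

Remarks on the chemistry (assumptions)
- Locants: ring carbons of all carbocyclic intermediates carry the target's numbers (C1–C10; C14 = methyl on C10, C15 = methyl on C4, C11–C13 = lactone carbons). For decalins, β is the face of C14. TBS = tert-butyldimethylsilyl, TES = triethylsilyl, TMS = trimethylsilyl, TIPS = triisopropylsilyl, PMB = 4-methoxybenzyl, Ms = methanesulfonyl.
- The target is (1R,4R,5R,6S,8S,10R). Decalin 22 and cyclodecenone 23 were checked centre by centre against it: C4, C6 and C8 have the target's sense, the diol is cis on the α face and the mesylate is equatorial. No descriptor needed correction.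
- C10 and C1: a closed aldol transition state from a C10-methyl enolate would put C14 syn to the C1 hydroxyl, which becomes the axial C1 epimer after ring closure and cannot fragment. The side chain is therefore attached first, C14 is added last by alkylation, and C1 is set on the rigid decalin by directed reduction of a C1 ketone.
- Stereorandom centres that are later destroyed or converged are written without a descriptor: the carbinol carbon of 9 and 10, C1 of 13–19, and the phosphonate-bearing carbon of 31–35.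
- The fragmentation is run on the free 4,5-diol with only a slight excess of base, which is consumed as mesylate leaves.

Step 1
Reactants: 1 methyl α-D-glucopyranoside; 2 4-methoxybenzaldehyde dimethyl acetal
Product: 3 methyl 4,6-O-[(R)-4-methoxybenzylidene]-α-D-glucopyranoside
Conditions: camphorsulfonic acid (cat.), DMF, 50 °C, 200 mbar
Reagents that add atoms: none
Why: Acid-catalysed transacetalisation with removal of methanol gives the thermodynamically preferred six-membered 4,6-acetal (trans-fused 1,3-dioxane, aryl equatorial, hence R at the acetal carbon) and leaves O2 and O3 free.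

Step 2
Reactants: 3 methyl 4,6-O-[(R)-4-methoxybenzylidene]-α-D-glucopyranoside
Product: 4 methyl 2-O-TBS-4,6-O-[(R)-4-methoxybenzylidene]-α-D-glucopyranoside
Conditions: TBSCl (1.05 equiv), imidazole, DMF, 0 °C → rt
Reagents that add atoms: tert-butyldimethylsilyl chloride, CC(C)(C)[Si](C)(C)Cl
Why: Regioselective O-silylation: in α-glucosides O2 is the more acidic and accessible of the two remaining hydroxyls (hydrogen bond to the cis anomeric oxygen), so one equivalent of the bulky silyl chloride should react there; no stereocentre is formed.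

Step 3
Reactants: 4 methyl 2-O-TBS-4,6-O-[(R)-4-methoxybenzylidene]-α-D-glucopyranoside
Product: 5 methyl 2-O-TBS-3-O-TES-4,6-O-[(R)-4-methoxybenzylidene]-α-D-glucopyranoside
Conditions: Et3SiOTf, 2,6-lutidine, CH2Cl2, −78 °C
Reagents that add atoms: triethylsilyl trifluoromethanesulfonate, CC[Si](CC)(CC)OS(=O)(=O)C(F)(F)F
Why: O-silylation of the remaining, hindered O3 with the reactive silyl triflate; base and low temperature leave the acetal intact.

Step 4
Reactants: 5 methyl 2-O-TBS-3-O-TES-4,6-O-[(R)-4-methoxybenzylidene]-α-D-glucopyranoside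
Product: 6 methyl 2-O-TBS-3-O-TES-4-O-PMB-α-D-glucopyranoside
Conditions: i-Bu2AlH, CH2Cl2, −78 → 0 °C; aq. potassium sodium tartrate work-up
Reagents that add atoms: none
Why: Reductive acetal opening: aluminium binds the less hindered O6, the C–O6 bond ionises and hydride reduces the oxocarbenium ion, so the PMB group stays on O4 and the primary hydroxyl is released.

Step 5
Reactants: 6 methyl 2-O-TBS-3-O-TES-4-O-PMB-α-D-glucopyranoside
Product: 7 methyl 6-deoxy-6-iodo-2-O-TBS-3-O-TES-4-O-PMB-α-D-glucopyranoside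
Conditions: I2, PPh3, imidazole, toluene, 60 °C
Reagents that add atoms: iodine, II
Why: Appel-type iodination converts the only free, primary hydroxyl into the iodide by SN2 displacement of the oxyphosphonium ion.

Step 6
Reactants: 7 methyl 6-deoxy-6-iodo-2-O-TBS-3-O-TES-4-O-PMB-α-D-glucopyranoside
Product: 8 methyl 6-deoxy-2-O-TBS-3-O-TES-4-O-PMB-α-D-xylo-hex-5-enopyranoside
Conditions: KOtBu, THF, 0 °C
Reagents that add atoms: none
Why: E2 dehydrohalogenation with a hindered alkoxide removes H5 and iodide to give the exocyclic enol ether needed for carbocyclisation.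

Step 7
Reactants: 8 methyl 6-deoxy-2-O-TBS-3-O-TES-4-O-PMB-α-D-xylo-hex-5-enopyranoside
Product: 9 (2S,3S,4S)-4-(TBS-oxy)-5-hydroxy-2-(PMB-oxy)-3-(TES-oxy)cyclohexan-1-one (C5 epimers)
Conditions: Hg(OCOCF3)2 (5 mol %), acetone/H2O (2:1), rt
Reagents that add atoms: water, O
Why: Ferrier carbocyclisation: oxymercuration of the enol ether releases methanol and the C1 aldehyde, and the α-mercurio ketone closes the six-membered carbocycle by intramolecular aldol addition, leaving the three ether-bearing centres untouched; the new carbinol centre is uncontrolled and is removed in step 8.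

Step 8
Reactants: 9 (2S,3S,4S)-4-(TBS-oxy)-5-hydroxy-2-(PMB-oxy)-3-(TES-oxy)cyclohexan-1-one
Product: 11 (4S,5S,6S)-4-(TBS-oxy)-6-(PMB-oxy)-5-(TES-oxy)cyclohex-2-en-1-one, via β-mesyloxy ketone 10 (not isolated)
Conditions: MsCl, Et3N, CH2Cl2, 0 °C → rt
Reagents that add atoms: none
Why: Sulfonylation of the β-hydroxyl and E1cB elimination through the ketone enolate give the conjugated enone, whose carbonyl is the future C5 and whose olefin is C10=C9.

Step 9
Reactants: 11 (4S,5S,6S)-4-(TBS-oxy)-6-(PMB-oxy)-5-(TES-oxy)cyclohex-2-en-1-one; 12 pent-4-enal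
Product: 13 (4S,5S,6S)-2-(1-hydroxypent-4-en-1-yl)-4-(TBS-oxy)-6-(PMB-oxy)-5-(TES-oxy)cyclohex-2-en-1-one (C1 epimers)
Conditions: imidazole (1 equiv), THF/1 M aq. NaHCO3 (1:1), rt
Reagents that add atoms: none
Why: Morita–Baylis–Hillman reaction: imidazole adds reversibly to C9, the derived enolate adds to the aldehyde through C10 and the catalyst is expelled, which attaches C1–C4 and C15 at C10 while keeping the enone; the C1 carbinol centre is not controlled and both epimers are carried on.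

Step 10
Reactants: 13 (4S,5S,6S)-2-(1-hydroxypent-4-en-1-yl)-4-(TBS-oxy)-6-(PMB-oxy)-5-(TES-oxy)cyclohex-2-en-1-one
Product: 14 trimethylsilyl ether of 13 at the C1 oxygen
Conditions: Me3SiCl, imidazole, CH2Cl2, 0 °C
Reagents that add atoms: chlorotrimethylsilane, C[Si](C)(C)Cl
Why: O-silylation masks the hydroxyl so that the following enolate is not a chelating dianion and the C1 oxygen stays a poor leaving group.

Step 11
Reactants: 14 trimethylsilyl ether of 13
Product: 16 (2S,4S,5S,6S)-2-methyl-2-[1-(trimethylsilyloxy)pent-4-en-1-yl]-4-(TBS-oxy)-6-(PMB-oxy)-5-(TES-oxy)cyclohexan-1-one (C14 β on C10; C1 epimers), via potassium C5–C10 enolate 15 (not isolated)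
Conditions: K[s-Bu3BH], THF, −78 °C; then MeI (excess), −78 → −30 °C
Reagents that add atoms: iodomethane, CI
Why: Reductive alkylation of an enone: 1,4-hydride addition at C9 gives the C5–C10 enolate regiospecifically, and methyl iodide then creates the quaternary C10 by axial attack on the half-chair with the three ring ethers pseudo-equatorial, i.e. anti to the C8 silyloxy group, which places C14 β and the side chain equatorial.

Step 12
Reactants: 16 (2S,4S,5S,6S)-2-methyl-2-[1-(trimethylsilyloxy)pent-4-en-1-yl]-4-(TBS-oxy)-6-(PMB-oxy)-5-(TES-oxy)cyclohexan-1-one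
Product: 17 (2S,4S,5S,6S)-2-methyl-2-[4-oxo-1-(trimethylsilyloxy)pentyl]-4-(TBS-oxy)-6-(PMB-oxy)-5-(TES-oxy)cyclohexan-1-one (C1 epimers)
Conditions: PdCl2 (10 mol %), Cu(OAc)2 (20 mol %), O2 (1 atm), N,N-dimethylacetamide/H2O (7:1), rt
Reagents that add atoms: water, O
Why: Tsuji–Wacker oxidation: Markovnikov hydroxypalladation of the terminal olefin and β-hydride elimination give the C4 methyl ketone, with acetate-buffered copper and oxygen as reoxidant so that silyl and PMB ethers survive.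

Step 13
Reactants: 17 (2S,4S,5S,6S)-2-methyl-2-[4-oxo-1-(trimethylsilyloxy)pentyl]-4-(TBS-oxy)-6-(PMB-oxy)-5-(TES-oxy)cyclohexan-1-one
Product: 19 6α-(PMB-oxy)-7β-(TES-oxy)-8α-(TBS-oxy)-4β,10β-dimethyl-trans-decalin-1ξ,4α,5α-triol, via trimethylsilyl ether diol 18 (not isolated)
Conditions: SmI2 (2.5 equiv), THF, −78 → 0 °C; then K2CO3, MeOH, rt
Reagents that add atoms: none
Why: Ketyl–carbonyl (pinacol) coupling: single-electron reduction of the α-alkoxy C5 ketone and samarium-bridged addition to the C4 ketone through a chair with the side chain equatorial on ring B should close ring A (6-exo) as the cis-4α,5α-diol with trans ring fusion, the metal bridge fixing the two oxygens cis and the equatorial tether fixing O5 axial; methanolysis then removes the trimethylsilyl group.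

Step 14
Reactants: 19 6α-(PMB-oxy)-7β-(TES-oxy)-8α-(TBS-oxy)-4β,10β-dimethyl-trans-decalin-1ξ,4α,5α-triol
Product: 20 4α,5α-dihydroxy-6α-(PMB-oxy)-7β-(TES-oxy)-8α-(TBS-oxy)-4β,10β-dimethyl-trans-decalin-1-one
Conditions: (COCl)2, DMSO, CH2Cl2, −78 °C; Et3N, −78 → 0 °C
Reagents that add atoms: none
Why: Swern oxidation (alkoxysulfonium ylide elimination) touches only the secondary C1 hydroxyl, so both C1 epimers converge on one ketone while the tertiary diol is inert.

Step 15
Reactants: 20 4α,5α-dihydroxy-6α-(PMB-oxy)-7β-(TES-oxy)-8α-(TBS-oxy)-4β,10β-dimethyl-trans-decalin-1-one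
Product: 21 6α-(PMB-oxy)-7β-(TES-oxy)-8α-(TBS-oxy)-4β,10β-dimethyl-trans-decalin-1β,4α,5α-triol
Conditions: Me4NBH(OAc)3, MeCN/AcOH (1:1), −20 °C
Reagents that add atoms: none
Why: Hydroxyl-directed Evans–Saksena reduction: the axial 5α-hydroxyl exchanges onto boron and delivers hydride to the α face of C1, the same face favoured by axial attack anti to C14, so the equatorial 1β-alcohol (1,3-anti to O5) should form, and the acidic medium excludes retro-aldol opening.

Step 16
Reactants: 21 6α-(PMB-oxy)-7β-(TES-oxy)-8α-(TBS-oxy)-4β,10β-dimethyl-trans-decalin-1β,4α,5α-triol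
Product: 22 4α,5α-dihydroxy-6α-(PMB-oxy)-7β-(TES-oxy)-8α-(TBS-oxy)-4β,10β-dimethyl-trans-decalin-1β-yl methanesulfonate
Conditions: MsCl, Et3N, CH2Cl2, −10 °C
Reagents that add atoms: methanesulfonyl chloride, CS(=O)(=O)Cl
Why: Sulfonylation discriminates the single secondary hydroxyl from the two tertiary ones, giving the equatorial mesylate cis to C14.

Step 17
Reactants: 22 4α,5α-dihydroxy-6α-(PMB-oxy)-7β-(TES-oxy)-8α-(TBS-oxy)-4β,10β-dimethyl-trans-decalin-1β-yl methanesulfonate
Product: 23 (1(10)E,4R,6S,7S,8S)-4-hydroxy-4,10-dimethyl-6-(PMB-oxy)-7-(TES-oxy)-8-(TBS-oxy)cyclodec-1(10)-en-5-one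
Conditions: KOtBu (1.1 equiv), THF, 0 °C; pH 7 phosphate buffer quench
Reagents that add atoms: none
Why: Wharton–Grob fragmentation, the heterolytic fragmentation of a 1,3-diol monosulfonate: the C5 alkoxide pushes electron density into the C5–C10 σ bond, which is antiperiplanar to the equatorial C1–O bond, so that C5=O forms, C5–C10 breaks, C1=C10 forms and mesylate leaves in one concerted event. No ring is closed; the ten-membered ring appears because the bond common to rings A and B is cut. No stereocentre is created, and the olefin geometry is dictated by the trans ring fusion, in which C9 on C10 is antiperiplanar to C2 on C1, so the E isomer should result. The step needs fragmentation to outrun oxetane formation, elimination of the mesylate and base-induced decay of the product (α-ketol shift, β-loss of the C7 silyloxy group); the equatorial mesylate cis to C14 provides the alignment, release of the 4β/10β dimethyl diaxial strain provides the driving force, and a bare excess of base at 0 °C, consumed as mesylate is expelled, limits exposure of the hydroxy ketone. The C4 hydroxyl and the C6, C7 and C8 centres pass through unchanged.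

Step 18
Reactants: 23 (1(10)E,4R,6S,7S,8S)-4-hydroxy-4,10-dimethyl-6-(PMB-oxy)-7-(TES-oxy)-8-(TBS-oxy)cyclodec-1(10)-en-5-one
Product: 24 (5S)-4,10-dimethyl-6-(PMB-oxy)-7-(TES-oxy)-8-(TBS-oxy)cyclodec-1(10)E-ene-4,5-diol (4,5-anti and 5,6-anti; other centres as in 23)
Conditions: Zn(BH4)2, Et2O, −20 → 0 °C
Reagents that add atoms: none
Why: Chelation-controlled hydride reduction: zinc bridges the C5 carbonyl to the C4 hydroxyl (or to the C6 ether), and in both five-membered chelates the open face is the one flanked by the smaller substituent (C15 at C4, H at C6), so hydride should give the 5S alcohol, anti to both neighbouring oxygens.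

Step 19
Reactants: 24 (5S)-4,10-dimethyl-6-(PMB-oxy)-7-(TES-oxy)-8-(TBS-oxy)cyclodec-1(10)E-ene-4,5-diol
Product: 26 (4R,5R)-4,5-epoxy-4,10-dimethyl-6-(PMB-oxy)-7-(TES-oxy)-8-(TBS-oxy)cyclodec-1(10)E-ene (trans epoxide), via C5 mesylate 25 (not isolated)
Conditions: MsCl, Et3N, CH2Cl2, −10 °C; then K2CO3, MeOH, 0 °C → rt
Reagents that add atoms: none
Why: Selective sulfonylation of the secondary C5 hydroxyl and intramolecular Williamson displacement by the C4 alkoxide (3-exo-tet) close the trans 4,5-epoxide with inversion at C5 and retention at C4, giving the 4R,5R configuration of the target.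

Step 20
Reactants: 26 (4R,5R)-4,5-epoxy-4,10-dimethyl-6-(PMB-oxy)-7-(TES-oxy)-8-(TBS-oxy)cyclodec-1(10)E-ene
Product: 27 (4R,5R)-4,5-epoxy-4,10-dimethyl-7-(TES-oxy)-8-(TBS-oxy)cyclodec-1(10)E-en-6-ol (C6 as in the target)
Conditions: DDQ, CH2Cl2/pH 7 phosphate buffer (10:1), 0 °C
Reagents that add atoms: none
Why: Oxidative PMB cleavage: DDQ abstracts hydride from the electron-rich benzylic position and water hydrolyses the oxocarbenium ion, freeing O6 under buffered conditions that spare silyl ethers, the epoxide and the trisubstituted olefin.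

Step 21
Reactants: 28 tert-butyl diethylphosphonoacetate; 29 (triisopropylsiloxy)methyl chloride
Product: 31 tert-butyl 2-(diethoxyphosphoryl)-3-(TIPS-oxy)propanoate (racemic), via sodium phosphonate carbanion 30 (not isolated)
Conditions: NaH, THF, 0 °C; then 29, 0 °C → rt
Reagents that add atoms: none
Why: C-alkylation of the stabilised phosphonoacetate carbanion with an α-chloro ether introduces the silyl-protected hydroxymethyl group that becomes C13.

Step 22
Reactants: 31 tert-butyl 2-(diethoxyphosphoryl)-3-(TIPS-oxy)propanoate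
Product: 32 2-(diethoxyphosphoryl)-3-(TIPS-oxy)propanoic acid (racemic)
Conditions: CF3CO2H, CH2Cl2, 0 °C
Reagents that add atoms: none
Why: Acidolysis of the tert-butyl ester by loss of 2-methylpropene gives the acid without touching the phosphonate or the robust primary TIPS ether.

Step 23
Reactants: 27 (4R,5R)-4,5-epoxy-4,10-dimethyl-7-(TES-oxy)-8-(TBS-oxy)cyclodec-1(10)E-en-6-ol; 32 2-(diethoxyphosphoryl)-3-(TIPS-oxy)propanoic acid
Product: 33 C6 ester of 27 with acid 32 (epimers at the phosphonate carbon)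
Conditions: EDC·HCl, DMAP, CH2Cl2, 0 °C → rt
Reagents that add atoms: none
Why: Carbodiimide-mediated (Steglich) esterification acylates the free C6 hydroxyl with retention at C6; the phosphonate-bearing carbon is stereorandom and becomes sp2 in step 25.

Step 24
Reactants: 33 C6 ester of 27 with acid 32
Product: 34 C7 alcohol (33 without the triethylsilyl group)
Conditions: HF·pyridine, pyridine, THF, 0 °C
Reagents that add atoms: none
Why: Buffered HF cleaves the triethylsilyl ether far faster than the secondary TBS and primary TIPS ethers, releasing only the C7 hydroxyl.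

Step 25
Reactants: 34 C7 alcohol
Product: 36 13-(TIPS-oxy)-8α-(TBS-oxy)-4α,5β-epoxygermacra-1(10)E,7(11)-dien-12,6α-olide, via C7 ketone 35 (not isolated)
Conditions: SO3·pyridine, DMSO, i-Pr2NEt, CH2Cl2, 0 °C; then LiCl, MeCN, rt
Reagents that add atoms: none
Why: Parikh–Doering oxidation gives the C7 ketone and, after addition of LiCl, the amine already present deprotonates the lithium-chelated phosphonate, whose intramolecular Horner–Wadsworth–Emmons reaction with C7 closes the five-membered butenolide (C7=C11) faster than β-loss of the silyloxymethyl oxygen or enolisation toward C6 or C8.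

Step 26
Reactants: 36 13-(TIPS-oxy)-8α-(TBS-oxy)-4α,5β-epoxygermacra-1(10)E,7(11)-dien-12,6α-olide
Product: 37 8α,13-dihydroxy-4α,5β-epoxygermacra-1(10)E,7(11)-dien-12,6α-olide
Conditions: Bu4NF, AcOH (1:1), THF, 0 °C → rt
Reagents that add atoms: none
Why: Fluoride desilylation buffered with acetic acid removes both remaining silyl ethers without generating a free C8 alkoxide, which could otherwise translactonise to the 12,8-olide.

Step 27
Reactants: 37 8α,13-dihydroxy-4α,5β-epoxygermacra-1(10)E,7(11)-dien-12,6α-olide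
Product: 38 13-acetoxy-8α-hydroxy-4α,5β-epoxygermacra-1(10)E,7(11)-dien-12,6α-olide
Conditions: AcCl (1.05 equiv), 2,4,6-collidine, CH2Cl2, −78 °C
Reagents that add atoms: acetyl chloride, CC(=O)Cl
Why: Kinetically selective O-acylation: at low temperature with a hindered base the primary allylic C13 hydroxyl reacts much faster than the secondary C8 hydroxyl.

Step 28
Reactants: 39 ethyl 2-(hydroxymethyl)acrylate
Product: 40 ethyl 2-[(TBS-oxy)methyl]acrylate
Conditions: TBSCl, imidazole, CH2Cl2, 0 °C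
Reagents that add atoms: tert-butyldimethylsilyl chloride, CC(C)(C)[Si](C)(C)Cl
Why: O-silylation of the primary allylic alcohol protects it for the later esterification.

Step 29
Reactants: 40 ethyl 2-[(TBS-oxy)methyl]acrylate
Product: 41 2-[(TBS-oxy)methyl]acrylic acid
Conditions: LiOH, THF/H2O, 0 °C → rt; then cold 1 M HCl to pH 4
Reagents that add atoms: lithium hydroxide, [Li+].[OH-]
Why: Saponification of the ethyl ester under conditions that leave the primary TBS ether and the acrylate intact.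

Step 30
Reactants: 38 13-acetoxy-8α-hydroxy-4α,5β-epoxygermacra-1(10)E,7(11)-dien-12,6α-olide; 41 2-[(TBS-oxy)methyl]acrylic acid
Product: 42 13-acetoxy-8α-{2-[(TBS-oxy)methyl]acryloyloxy}-4α,5β-epoxygermacra-1(10)E,7(11)-dien-12,6α-olide
Conditions: EDC·HCl, DMAP, CH2Cl2, 0 °C → rt
Reagents that add atoms: none
Why: Steglich esterification acylates the C8 hydroxyl with retention; the silyl ether prevents self-condensation of the hydroxy acid.

Step 31
Reactants: 42 13-acetoxy-8α-{2-[(TBS-oxy)methyl]acryloyloxy}-4α,5β-epoxygermacra-1(10)E,7(11)-dien-12,6α-olide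
Product: 43 13-acetoxy-8α-[2-(hydroxymethyl)acryloyloxy]-4α,5β-epoxygermacra-1(10)E,7(11)-dien-12,6α-olide
Conditions: HF·pyridine, pyridine, THF, 0 °C → rt
Reagents that add atoms: none
Why: Pyridine-buffered HF removes the primary allylic TBS ether while the acetate, both unsaturated esters, the epoxide and the olefin should survive.

Step 32
Reactants: 43 13-acetoxy-8α-[2-(hydroxymethyl)acryloyloxy]-4α,5β-epoxygermacra-1(10)E,7(11)-dien-12,6α-olide
Product: 44 (1R,4R,5R,6S,8S,10R)-13-acetoxy-1β,10α:4α,5β-diepoxy-8α-[2-(hydroxymethyl)acryloyloxy]germacr-7(11)-en-12,6α-olide (CNP0282791.1)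
Conditions: mCPBA, NaHCO3, CH2Cl2, 0 °C
Reagents that add atoms: 3-chloroperoxybenzoic acid, OOC(=O)c1cccc(Cl)c1
Why: Prilezhaev epoxidation: the peracid reacts only with the electron-rich trisubstituted C1=C10 olefin (acrylate and butenolide olefins are electron-poor) and should approach from the outer face of the ring in its crown conformer with C14 and C15 syn, giving the trans 1β,10α-epoxide, 1R,10R.

Compound list
1 | methyl α-D-glucopyranoside | OC[C@H]1O[C@H](OC)[C@H](O)[C@@H](O)[C@@H]1O | starting material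
2 | 4-methoxybenzaldehyde dimethyl acetal | COc1ccc(cc1)C(OC)OC | starting material
3 | methyl 4,6-O-[(R)-4-methoxybenzylidene]-α-D-glucopyranoside | COc1ccc(cc1)[C@@H]2OC[C@H]3O[C@H](OC)[C@H](O)[C@@H](O)[C@@H]3O2 | intermediate
4 | methyl 2-O-TBS-4,6-O-[(R)-4-methoxybenzylidene]-α-D-glucopyranoside | COc1ccc(cc1)[C@@H]2OC[C@H]3O[C@H](OC)[C@H](O[Si](C)(C)C(C)(C)C)[C@@H](O)[C@@H]3O2 | intermediate
5 | methyl 2-O-TBS-3-O-TES-4,6-O-[(R)-4-methoxybenzylidene]-α-D-glucopyranoside | COc1ccc(cc1)[C@@H]2OC[C@H]3O[C@H](OC)[C@H](O[Si](C)(C)C(C)(C)C)[C@@H](O[Si](CC)(CC)CC)[C@@H]3O2 | intermediate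
6 | methyl 2-O-TBS-3-O-TES-4-O-PMB-α-D-glucopyranoside | OC[C@H]1O[C@H](OC)[C@H](O[Si](C)(C)C(C)(C)C)[C@@H](O[Si](CC)(CC)CC)[C@@H]1OCc2ccc(OC)cc2 | intermediate
7 | methyl 6-deoxy-6-iodo-2-O-TBS-3-O-TES-4-O-PMB-α-D-glucopyranoside | IC[C@H]1O[C@H](OC)[C@H](O[Si](C)(C)C(C)(C)C)[C@@H](O[Si](CC)(CC)CC)[C@@H]1OCc2ccc(OC)cc2 | intermediate
8 | methyl 6-deoxy-2-O-TBS-3-O-TES-4-O-PMB-α-D-xylo-hex-5-enopyranoside | C=C1O[C@H](OC)[C@H](O[Si](C)(C)C(C)(C)C)[C@@H](O[Si](CC)(CC)CC)[C@@H]1OCc2ccc(OC)cc2 | intermediate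
9 | (2S,3S,4S)-4-(TBS-oxy)-5-hydroxy-2-(PMB-oxy)-3-(TES-oxy)cyclohexan-1-one, C5 epimers | O=C1CC(O)[C@H](O[Si](C)(C)C(C)(C)C)[C@@H](O[Si](CC)(CC)CC)[C@@H]1OCc2ccc(OC)cc2 | intermediate
10 | 5-O-methanesulfonate of 9 (not isolated) | O=C1CC(OS(C)(=O)=O)[C@H](O[Si](C)(C)C(C)(C)C)[C@@H](O[Si](CC)(CC)CC)[C@@H]1OCc2ccc(OC)cc2 | intermediate
11 | (4S,5S,6S)-4-(TBS-oxy)-6-(PMB-oxy)-5-(TES-oxy)cyclohex-2-en-1-one | O=C1C=C[C@H](O[Si](C)(C)C(C)(C)C)[C@@H](O[Si](CC)(CC)CC)[C@@H]1OCc2ccc(OC)cc2 | intermediate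
12 | pent-4-enal | C=CCCC=O | starting material
13 | (4S,5S,6S)-2-(1-hydroxypent-4-en-1-yl)-4-(TBS-oxy)-6-(PMB-oxy)-5-(TES-oxy)cyclohex-2-en-1-one, C1 epimers | O=C1C(C(O)CCC=C)=C[C@H](O[Si](C)(C)C(C)(C)C)[C@@H](O[Si](CC)(CC)CC)[C@@H]1OCc2ccc(OC)cc2 | intermediate
14 | trimethylsilyl ether of 13 | O=C1C(C(O[Si](C)(C)C)CCC=C)=C[C@H](O[Si](C)(C)C(C)(C)C)[C@@H](O[Si](CC)(CC)CC)[C@@H]1OCc2ccc(OC)cc2 | intermediate
15 | potassium C5–C10 enolate from 1,4-reduction of 14 (not isolated) | [K+].[O-]C1=C(C(O[Si](C)(C)C)CCC=C)C[C@H](O[Si](C)(C)C(C)(C)C)[C@@H](O[Si](CC)(CC)CC)[C@@H]1OCc2ccc(OC)cc2 | intermediate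
16 | (2S,4S,5S,6S)-2-methyl-2-[1-(trimethylsilyloxy)pent-4-en-1-yl]-4-(TBS-oxy)-6-(PMB-oxy)-5-(TES-oxy)cyclohexan-1-one, C1 epimers | O=C1[C@](C)(C(O[Si](C)(C)C)CCC=C)C[C@H](O[Si](C)(C)C(C)(C)C)[C@@H](O[Si](CC)(CC)CC)[C@@H]1OCc2ccc(OC)cc2 | intermediate
17 | (2S,4S,5S,6S)-2-methyl-2-[4-oxo-1-(trimethylsilyloxy)pentyl]-4-(TBS-oxy)-6-(PMB-oxy)-5-(TES-oxy)cyclohexan-1-one, C1 epimers | O=C1[C@](C)(C(O[Si](C)(C)C)CCC(C)=O)C[C@H](O[Si](C)(C)C(C)(C)C)[C@@H](O[Si](CC)(CC)CC)[C@@H]1OCc2ccc(OC)cc2 | intermediate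
18 | 1ξ-(trimethylsilyloxy)-6α-(PMB-oxy)-7β-(TES-oxy)-8α-(TBS-oxy)-4β,10β-dimethyl-trans-decalin-4α,5α-diol (not isolated) | C[Si](C)(C)OC1CC[C@@](C)(O)[C@]2(O)[C@@H](OCc3ccc(OC)cc3)[C@H](O[Si](CC)(CC)CC)[C@@H](O[Si](C)(C)C(C)(C)C)C[C@@]12C | intermediate
19 | 6α-(PMB-oxy)-7β-(TES-oxy)-8α-(TBS-oxy)-4β,10β-dimethyl-trans-decalin-1ξ,4α,5α-triol | OC1CC[C@@](C)(O)[C@]2(O)[C@@H](OCc3ccc(OC)cc3)[C@H](O[Si](CC)(CC)CC)[C@@H](O[Si](C)(C)C(C)(C)C)C[C@@]12C | intermediate
20 | 4α,5α-dihydroxy-6α-(PMB-oxy)-7β-(TES-oxy)-8α-(TBS-oxy)-4β,10β-dimethyl-trans-decalin-1-one | O=C1CC[C@@](C)(O)[C@]2(O)[C@@H](OCc3ccc(OC)cc3)[C@H](O[Si](CC)(CC)CC)[C@@H](O[Si](C)(C)C(C)(C)C)C[C@@]12C | intermediate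
21 | 6α-(PMB-oxy)-7β-(TES-oxy)-8α-(TBS-oxy)-4β,10β-dimethyl-trans-decalin-1β,4α,5α-triol | O[C@@H]1CC[C@@](C)(O)[C@]2(O)[C@@H](OCc3ccc(OC)cc3)[C@H](O[Si](CC)(CC)CC)[C@@H](O[Si](C)(C)C(C)(C)C)C[C@@]12C | intermediate
22 | 4α,5α-dihydroxy-6α-(PMB-oxy)-7β-(TES-oxy)-8α-(TBS-oxy)-4β,10β-dimethyl-trans-decalin-1β-yl methanesulfonate | CS(=O)(=O)O[C@@H]1CC[C@@](C)(O)[C@]2(O)[C@@H](OCc3ccc(OC)cc3)[C@H](O[Si](CC)(CC)CC)[C@@H](O[Si](C)(C)C(C)(C)C)C[C@@]12C | intermediate
23 | (1(10)E,4R,6S,7S,8S)-4-hydroxy-4,10-dimethyl-6-(PMB-oxy)-7-(TES-oxy)-8-(TBS-oxy)cyclodec-1(10)-en-5-one | O([Si](C)(C)C(C)(C)C)[C@H]1C/C(C)=C/CC[C@@](C)(O)C(=O)[C@@H](OCc2ccc(OC)cc2)[C@@H]1O[Si](CC)(CC)CC | intermediate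
24 | (5S)-4,10-dimethyl-6-(PMB-oxy)-7-(TES-oxy)-8-(TBS-oxy)cyclodec-1(10)E-ene-4,5-diol, other centres as in 23 | O([Si](C)(C)C(C)(C)C)[C@H]1C/C(C)=C/CC[C@@](C)(O)[C@@H](O)[C@@H](OCc2ccc(OC)cc2)[C@@H]1O[Si](CC)(CC)CC | intermediate
25 | 5-O-methanesulfonate of 24 (not isolated) | O([Si](C)(C)C(C)(C)C)[C@H]1C/C(C)=C/CC[C@@](C)(O)[C@@H](OS(C)(=O)=O)[C@@H](OCc2ccc(OC)cc2)[C@@H]1O[Si](CC)(CC)CC | intermediate
26 | (4R,5R)-4,5-epoxy-4,10-dimethyl-6-(PMB-oxy)-7-(TES-oxy)-8-(TBS-oxy)cyclodec-1(10)E-ene | O([Si](C)(C)C(C)(C)C)[C@H]1C/C(C)=C/CC[C@@]2(C)O[C@@H]2[C@@H](OCc3ccc(OC)cc3)[C@@H]1O[Si](CC)(CC)CC | intermediate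
27 | (4R,5R)-4,5-epoxy-4,10-dimethyl-7-(TES-oxy)-8-(TBS-oxy)cyclodec-1(10)E-en-6-ol | O([Si](C)(C)C(C)(C)C)[C@H]1C/C(C)=C/CC[C@@]2(C)O[C@@H]2[C@@H](O)[C@@H]1O[Si](CC)(CC)CC | intermediate
28 | tert-butyl diethylphosphonoacetate | CCOP(=O)(OCC)CC(=O)OC(C)(C)C | starting material
29 | (triisopropylsiloxy)methyl chloride | ClCO[Si](C(C)C)(C(C)C)C(C)C | starting material
30 | sodium salt of the carbanion of 28 (not isolated) | [Na+].CCOP(=O)(OCC)[CH-]C(=O)OC(C)(C)C | intermediate
31 | tert-butyl 2-(diethoxyphosphoryl)-3-(TIPS-oxy)propanoate, racemic | CCOP(=O)(OCC)C(CO[Si](C(C)C)(C(C)C)C(C)C)C(=O)OC(C)(C)C | intermediate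
32 | 2-(diethoxyphosphoryl)-3-(TIPS-oxy)propanoic acid, racemic | CCOP(=O)(OCC)C(CO[Si](C(C)C)(C(C)C)C(C)C)C(=O)O | intermediate
33 | C6 ester of 27 with acid 32, epimers at the phosphonate carbon | O([Si](C)(C)C(C)(C)C)[C@H]1C/C(C)=C/CC[C@@]2(C)O[C@@H]2[C@@H](OC(=O)C(CO[Si](C(C)C)(C(C)C)C(C)C)P(=O)(OCC)OCC)[C@@H]1O[Si](CC)(CC)CC | intermediate
34 | C7 alcohol from 33 | O([Si](C)(C)C(C)(C)C)[C@H]1C/C(C)=C/CC[C@@]2(C)O[C@@H]2[C@@H](OC(=O)C(CO[Si](C(C)C)(C(C)C)C(C)C)P(=O)(OCC)OCC)[C@@H]1O | intermediate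
35 | C7 ketone from 34 (not isolated) | O([Si](C)(C)C(C)(C)C)[C@H]1C/C(C)=C/CC[C@@]2(C)O[C@@H]2[C@@H](OC(=O)C(CO[Si](C(C)C)(C(C)C)C(C)C)P(=O)(OCC)OCC)C1=O | intermediate
36 | 13-(TIPS-oxy)-8α-(TBS-oxy)-4α,5β-epoxygermacra-1(10)E,7(11)-dien-12,6α-olide | CC(C)(C)[Si](C)(C)O[C@H]1C/C(C)=C/CC[C@@]2(C)O[C@@H]2[C@H]2OC(=O)C(CO[Si](C(C)C)(C(C)C)C(C)C)=C12 | intermediate
37 | 8α,13-dihydroxy-4α,5β-epoxygermacra-1(10)E,7(11)-dien-12,6α-olide | O[C@H]1C/C(C)=C/CC[C@@]2(C)O[C@@H]2[C@H]2OC(=O)C(CO)=C12 | intermediate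
38 | 13-acetoxy-8α-hydroxy-4α,5β-epoxygermacra-1(10)E,7(11)-dien-12,6α-olide | O[C@H]1C/C(C)=C/CC[C@@]2(C)O[C@@H]2[C@H]2OC(=O)C(COC(C)=O)=C12 | intermediate
39 | ethyl 2-(hydroxymethyl)acrylate | C=C(CO)C(=O)OCC | starting material
40 | ethyl 2-[(TBS-oxy)methyl]acrylate | C=C(CO[Si](C)(C)C(C)(C)C)C(=O)OCC | intermediate
41 | 2-[(TBS-oxy)methyl]acrylic acid | C=C(CO[Si](C)(C)C(C)(C)C)C(=O)O | intermediate
42 | 13-acetoxy-8α-{2-[(TBS-oxy)methyl]acryloyloxy}-4α,5β-epoxygermacra-1(10)E,7(11)-dien-12,6α-olide | C=C(CO[Si](C)(C)C(C)(C)C)C(=O)O[C@H]1C/C(C)=C/CC[C@@]2(C)O[C@@H]2[C@H]2OC(=O)C(COC(C)=O)=C12 | intermediate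
43 | 13-acetoxy-8α-[2-(hydroxymethyl)acryloyloxy]-4α,5β-epoxygermacra-1(10)E,7(11)-dien-12,6α-olide | C=C(CO)C(=O)O[C@H]1C/C(C)=C/CC[C@@]2(C)O[C@@H]2[C@H]2OC(=O)C(COC(C)=O)=C12 | intermediate
44 | (1R,4R,5R,6S,8S,10R)-13-acetoxy-1β,10α:4α,5β-diepoxy-8α-[2-(hydroxymethyl)acryloyloxy]germacr-7(11)-en-12,6α-olide | C=C(CO)C(=O)O[C@H]1C[C@@]2(C)O[C@@H]2CC[C@@]2(C)O[C@@H]2[C@H]2OC(=O)C(COC(C)=O)=C12 | target

Total step count: 32 (28 on the main line, 2 for acid 32, 2 for acid 41).
Longest linear sequence: 28 steps, from 1 to 44 (steps 1–20, 23–27 and 30–32).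

Steps most likely to fail

Step 17 (fragmentation). Under base the liberated tertiary α-hydroxy ketone may rearrange by α-ketol shift, or the diol may be ionised unproductively at O4 so that side reactions compete with fragmentation. The fallback lets only the C5 oxygen be ionised and delivers the ketone already protected. From mesylate 22, selective silylation of the more accessible equatorial C4 hydroxyl (Me3SiCl, imidazole, DMF) should give the C4-O-trimethylsilyl mesylate F1. KN(SiMe3)2 (1.05 equiv, THF, −78 → 0 °C) should fragment it to the 4-(trimethylsilyloxy)cyclodecenone F2. Zn(BH4)2, now chelated through O6, should give the 5S alcohol F3, and K2CO3 in MeOH removes the trimethylsilyl group, rejoining the route at diol 24.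

Step 13 (pinacol closure of ring A). Ring A may close with the cis ring fusion (diol on the β face), because the desired chair carries C14 and C15 syn-diaxial. The fallback sets C4 and C5 by osmylation instead of by the coupling. From diketone 17 the SmI2 coupling is used only to make the C4–C5 bond, and the cis-diol of either ring fusion F4 is converted into the cyclic thiocarbonate F5 (thiophosgene, DMAP). Corey–Winter fragmentation (P(OMe)3, heat) gives the tetrasubstituted Δ4-octalin F6. OsO4 (pyridine; NaHSO3 work-up) should add to the α face, anti to the axial C14, giving 18 and, after the methanolysis of step 13, triol 19.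

Step 11 (quaternary C10). Facial selectivity in the C-methylation may be lost because the stereorandom C1 centre can oppose the ring bias in one epimer, or silyloxide may be lost from the enolate by β-elimination. The fallback methylates a planar β-diketone enolate that has no C1 stereocentre and no β leaving group. From adduct 13, conjugate reduction with [(Ph3P)CuH]6 should give the β-hydroxy ketone F7, and Dess–Martin oxidation the β-diketone F8. K2CO3 and MeI in acetone should give the C10-methylated 1,3-diketone F9, again by attack anti to the C8 silyloxy group. NaBH4 at −78 °C should reduce the less hindered side-chain ketone to the hydroxy ketone F10 (either C1 epimer serves), and silylation as in step 10 rejoins the route at 16.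

Further compounds
F1 | step 17 | C4-O-trimethylsilyl derivative of mesylate 22 | CS(=O)(=O)O[C@@H]1CC[C@@](C)(O[Si](C)(C)C)[C@]2(O)[C@@H](OCc3ccc(OC)cc3)[C@H](O[Si](CC)(CC)CC)[C@@H](O[Si](C)(C)C(C)(C)C)C[C@@]12C
F2 | step 17 | 4-(trimethylsilyloxy) analogue of cyclodecenone 23 | O([Si](C)(C)C(C)(C)C)[C@H]1C/C(C)=C/CC[C@@](C)(O[Si](C)(C)C)C(=O)[C@@H](OCc2ccc(OC)cc2)[C@@H]1O[Si](CC)(CC)CC
F3 | step 17 | C4-O-trimethylsilyl ether of diol 24 | O([Si](C)(C)C(C)(C)C)[C@H]1C/C(C)=C/CC[C@@](C)(O[Si](C)(C)C)[C@@H](O)[C@@H](OCc2ccc(OC)cc2)[C@@H]1O[Si](CC)(CC)CC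
F4 | step 13 | cis-4,5-diol of either ring fusion, C1 trimethylsilyl ether (C4 and C5 unassigned) | C[Si](C)(C)OC1CCC(C)(O)C2(O)[C@@H](OCc3ccc(OC)cc3)[C@H](O[Si](CC)(CC)CC)[C@@H](O[Si](C)(C)C(C)(C)C)C[C@@]12C
F5 | step 13 | 4,5-cyclic thiocarbonate of F4 | C[Si](C)(C)OC1CCC2(C)OC(=S)OC23[C@@H](OCc4ccc(OC)cc4)[C@H](O[Si](CC)(CC)CC)[C@@H](O[Si](C)(C)C(C)(C)C)C[C@@]13C
F6 | step 13 | Δ4-octalin (C4=C5) with C1 trimethylsilyl ether | C[Si](C)(C)OC1CCC(C)=C2[C@@H](OCc3ccc(OC)cc3)[C@H](O[Si](CC)(CC)CC)[C@@H](O[Si](C)(C)C(C)(C)C)C[C@@]12C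
F7 | step 11 | 2-(1-hydroxypent-4-en-1-yl)cyclohexanone from 1,4-reduction of 13 | O=C1C(C(O)CCC=C)C[C@H](O[Si](C)(C)C(C)(C)C)[C@@H](O[Si](CC)(CC)CC)[C@@H]1OCc2ccc(OC)cc2
F8 | step 11 | 2-(pent-4-enoyl)cyclohexanone (β-diketone) | O=C1C(C(=O)CCC=C)C[C@H](O[Si](C)(C)C(C)(C)C)[C@@H](O[Si](CC)(CC)CC)[C@@H]1OCc2ccc(OC)cc2
F9 | step 11 | 2-methyl-2-(pent-4-enoyl)cyclohexanone, C14 β | O=C1[C@](C)(C(=O)CCC=C)C[C@H](O[Si](C)(C)C(C)(C)C)[C@@H](O[Si](CC)(CC)CC)[C@@H]1OCc2ccc(OC)cc2
F10 | step 11 | 2-methyl-2-(1-hydroxypent-4-en-1-yl)cyclohexanone (16 without the trimethylsilyl group) | O=C1[C@](C)(C(O)CCC=C)C[C@H](O[Si](C)(C)C(C)(C)C)[C@@H](O[Si](CC)(CC)CC)[C@@H]1OCc2ccc(OC)cc2
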